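(The runs were computed on assumed constants.)

Start from a small charge: 0.050 M of solid Q, which reaches E as L. Here c(L) means dissolved L.

| flask | Q | E | remark | time |
|---|---|---|---|---|
| alder | 0.050 M | 1.2 equiv | run made earlier |  |
| larch | 0.050 M | 2.7 equiv | run made earlier |  |
| flask | 0.050 M | 1.80 equiv |  | 12 min |

| run | time / min | Z / % | L / % |
|---|---|---|---|
| alder | 1.50 | 0 | 12 |
| alder | 3.00 | 1 | 21 |
| alder | 5.00 | 4 | 26 |
| alder | 6.00 | 10 | 26 |
| alder | 8.00 | 32 | 11 |
| alder | 10.0 | 54 | 7 |
| alder | 12.0 | 70 | 6 |
| larch | 0.667 | 0 | 6 |
| larch | 2.00 | 0 | 16 |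
| larch | 3.00 | 2 | 18 |
| larch | 5.00 | 31 | 2 |
| larch | 8.00 | 64 | 3 |
| larch | 10.0 | 83 | 3 |
| larch | 12.0 | 98 | 0 |

(readings scatter by 1.5 percentage points)

- solid, in amounts per volume of the solution: Q
- the numbers in the tables scatter with a standard deviation of 1.5 percentage points
- at the start none of Q is in solution
- L is what Q becomes in solution
- L means what is dissolved; the solid is not counted in it

- the Z standing at 12 min, as a percentage of the Q charged
- concentration of L in solution at 12 min, in percent of saturation

Read two times from the runs. Take the late climb of Z in alder, 32% to 70%, and in larch, 31% to 98%, and stretch each over a full charge: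

t_feed = 10.5 min (alder), 10.4 min (larch), mean 10.5 min

Call this mean the feed time, the time the steady climb of Z needs for the whole charge. E differs 2.25-fold between the runs, yet the two times match, so treat the dissolving of Q as the rate-limiting step during the climb.

E moves the second time, the lag, which is the end time minus the Z share times t_feed:

t_lag = 4.66 min (alder), 1.72 min (larch)

The flask's 1.80 equiv is the geometric mean of the two charges, so take the geometric mean of the lags:

t_lag = 2.83 min

Z = (t − t_lag)/t_feed = 87.4%

The forecast, holding that “After takeoff, the process is dissolution-limited”, gives Z 85% (78% to 91%), less than my figure, and c(L) at 11% of saturation (6% to 20%).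

The flask gives Z 91.2% and c(L) at 10.6% of saturation.

    L + E + X → Z + 2 X (k = 20.0 L² mol⁻² s⁻¹)
    L + E → Z + X (k = 0.00210 L mol⁻¹ s⁻¹)
    Q ⇌ L, rate k3*(cs3 - [L]) while solid is left; crystals form when [L] > cs3 (solubility = 19.0 mM, k = 0.00480 s⁻¹)

At 12.0 min the flask still holds Q 4.81% and L 4.02%. Read backward through t_feed, its lag is 2.44 min, against my 2.83 min.

For the neighbour flask with 0.030 M of Q, assume the same feed in molar terms, so t_feed = 6.29 min. Assuming the flask's lag there too, the feed offers 152% of that charge by 12 min, so expect the solid gone; computed for that neighbour flask, Z stands at 95.7%, L at 4.29% and Q at 0%.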